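**Plan**

- Retrosynthesis: the two aryl methoxymethyl (MOM) ethers are removed last; ring C is then cut in one stroke at O1–C8a and C2–C3, giving a ring A 2-fluoroaryl ketone (as its silyl enol ether) and the ring B aldehyde.
- Enabling feature: the C4 carbonyl sits on C4a, ortho to C8a. It makes C3 nucleophilic (enol silane) and makes a C8a–F bond electrophilic (addition–elimination), so one aldehyde C=O can be stitched across C3 and C8a of ring A (formal [4+2]).
- Ring A piece: 4-bromo-3-fluorophenol is iodinated at both ortho positions, MOM-protected, prenylated twice (Stille), then acylated at the bromine-bearing carbon (Br–Li exchange, Weinreb amide). Ring B piece: 4-hydroxy-3-iodobenzaldehyde, MOM protection, Stille prenylation.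
- Forward order: ring A and ring B are fully substituted first; ring C is closed last by aldol then intramolecular SNAr in one flask; acid then frees the phenols.
- Stereochemistry: C2 (R) comes from catalyst-controlled Si-face attack on the aldehyde (chiral acyloxyborane Mukaiyama aldol). C3 (R) is set thermodynamically (2,3-trans) by enolisation of the 3-hydroxy ketone while the 4'-oxygen is still capped.
- Helpers removed on the way: fluorine (leaving group at C8a), the Me3Si and tBuMe2Si groups (lost in the key step), the two MOM groups (last step).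

Key step: step 9

Remark: the (2S,3S)-tartrate-derived acyloxyborane is taken to direct attack to the Si face of the ring B aldehyde, by analogy with the Re-face attack on benzaldehyde expected of the (2R,3R) catalyst; if a model aldol shows the opposite sense, the enantiomeric ligand is used.

**Route**

Step 1
Reactants: 1 4-bromo-3-fluorophenol
Product: 2 4-bromo-3-fluoro-2,6-diiodophenol
Conditions: N-iodosuccinimide (2.2 equiv), TsOH·H2O (10 mol %), MeCN, 0 °C to rt
Reagents that add atoms: N-iodosuccinimide, O=C1CCC(=O)N1I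
Why: Electrophilic aromatic iodination, in which the hydroxyl group directs to its two free ortho positions (para is blocked by bromine), so both future prenyl sites are marked at once.

Step 2
Reactants: 2 4-bromo-3-fluoro-2,6-diiodophenol
Product: 3 1-bromo-2-fluoro-3,5-diiodo-4-(methoxymethoxy)benzene
Conditions: MeOCH2Cl (1.5 equiv), iPr2NEt (2 equiv), CH2Cl2, 0 °C to rt
Reagents that add atoms: chloromethyl methyl ether, COCCl
Why: O-alkylation of the acidic phenol to its MOM acetal, which keeps the oxygen neutral (no phenoxide to deactivate the later SNAr) and tolerates organolithium, palladium and fluoride steps.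

Step 3
Reactants: 3 1-bromo-2-fluoro-3,5-diiodo-4-(methoxymethoxy)benzene
Product: 4 1-bromo-2-fluoro-4-(methoxymethoxy)-3,5-bis(3-methylbut-2-en-1-yl)benzene
Conditions: tributyl(3-methylbut-2-en-1-yl)stannane (2.3 equiv), Pd(PPh3)4 (5 mol %), DMF, 70 °C
Reagents that add atoms: tributyl(3-methylbut-2-en-1-yl)stannane, CCCC[Sn](CCCC)(CCCC)CC=C(C)C
Why: Twofold Stille coupling, in which the zerovalent palladium catalyst inserts into the two C–I bonds much faster than into C–Br or C–F and the stannane transfers the prenyl group through its CH2 terminus, so the bromine is kept for step 5.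

Step 4
Reactants: 5 methyl 2-[(tert-butyldimethylsilyl)oxy]acetate
Product: 6 2-[(tert-butyldimethylsilyl)oxy]-N-methoxy-N-methylacetamide
Conditions: MeNH(OMe)·HCl (1.5 equiv), iPrMgCl (3.0 equiv), THF, −20 °C
Reagents that add atoms: N,O-dimethylhydroxylamine hydrochloride, CNOC.Cl
Why: Aminolysis of the ester by the magnesium amide of N,O-dimethylhydroxylamine (Weinreb amide formation) gives an acyl donor that stops at the ketone stage.

Step 5
Reactants: 4 1-bromo-2-fluoro-4-(methoxymethoxy)-3,5-bis(3-methylbut-2-en-1-yl)benzene; 6 2-[(tert-butyldimethylsilyl)oxy]-N-methoxy-N-methylacetamide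
Product: 8 2-[(tert-butyldimethylsilyl)oxy]-1-[2-fluoro-4-(methoxymethoxy)-3,5-bis(3-methylbut-2-en-1-yl)phenyl]ethan-1-one, via aryllithium 7 (not isolated)
Conditions: n-BuLi (1.05 equiv), THF, −78 °C, 15 min; then 6 (1.15 equiv), −78 to −50 °C; aq. NH4Cl
Reagents that add atoms: none
Why: Bromine–lithium exchange followed by Weinreb ketone synthesis, with the 2-fluoroaryllithium kept at −78 °C so that it does not lose LiF to an aryne and the chelated tetrahedral adduct preventing a second addition.

Step 6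
Reactants: 8 2-[(tert-butyldimethylsilyl)oxy]-1-[2-fluoro-4-(methoxymethoxy)-3,5-bis(3-methylbut-2-en-1-yl)phenyl]ethan-1-one
Product: 10 tert-butyl{[(Z)-2-[2-fluoro-4-(methoxymethoxy)-3,5-bis(3-methylbut-2-en-1-yl)phenyl]-2-[(trimethylsilyl)oxy]ethenyl]oxy}dimethylsilane, via lithium enolate 9 (not isolated)
Conditions: LiN(SiMe3)2 (1.1 equiv), THF, −78 °C; then Me3SiCl (1.3 equiv), −78 to 0 °C; pentane, filtration, used crude
Reagents that add atoms: chlorotrimethylsilane, C[Si](C)(C)Cl
Why: Kinetic deprotonation and O-silylation (silyl enol ether formation), where allylic strain between the aryl ring and the C3 substituent should favour the Z-enolate as with aryl ethyl ketones, and the outcome of step 9 does not depend on this geometry.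

Step 7
Reactants: 11 4-hydroxy-3-iodobenzaldehyde
Product: 12 3-iodo-4-(methoxymethoxy)benzaldehyde
Conditions: MeOCH2Cl (1.3 equiv), iPr2NEt (1.8 equiv), CH2Cl2, 0 °C to rt
Reagents that add atoms: chloromethyl methyl ether, COCCl
Why: O-alkylation to the MOM acetal, which prevents phenoxide formation (a para-phenoxide would make the aldehyde unreactive and would later open a quinone methide pathway at C2).

Step 8
Reactants: 12 3-iodo-4-(methoxymethoxy)benzaldehyde
Product: 13 4-(methoxymethoxy)-3-(3-methylbut-2-en-1-yl)benzaldehyde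
Conditions: tributyl(3-methylbut-2-en-1-yl)stannane (1.2 equiv), Pd(PPh3)4 (5 mol %), DMF, 80 °C
Reagents that add atoms: tributyl(3-methylbut-2-en-1-yl)stannane, CCCC[Sn](CCCC)(CCCC)CC=C(C)C
Why: Stille coupling of the aryl iodide with linear prenyl transfer, tolerated by the aldehyde and the MOM ether.

Step 9
Reactants: 10 tert-butyl{[(Z)-2-[2-fluoro-4-(methoxymethoxy)-3,5-bis(3-methylbut-2-en-1-yl)phenyl]-2-[(trimethylsilyl)oxy]ethenyl]oxy}dimethylsilane; 13 4-(methoxymethoxy)-3-(3-methylbut-2-en-1-yl)benzaldehyde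
Product: 17 (2R,3R)-3-hydroxy-7-(methoxymethoxy)-2-[4-(methoxymethoxy)-3-(3-methylbut-2-en-1-yl)phenyl]-6,8-bis(3-methylbut-2-en-1-yl)-2,3-dihydro-4H-chromen-4-one, via syn-aldol silyl ether 14 (not isolated), via cis-3-silyloxychromanone 15 (not isolated), via cis-3-hydroxychromanone 16 (not isolated)
Conditions: chiral acyloxyborane made in the flask from (2S,3S)-2-O-(2,6-diisopropoxybenzoyl)tartaric acid and BH3·THF (20 mol %), EtCN, −78 °C; then Bu4NF (2.5 equiv, THF), −78 to 0 °C, then rt, argon, degassed; aq. NH4Cl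
Reagents that add atoms: none
Why: The acyloxyborane binds aldehyde 13 and exposes its Si face to the nucleophilic C3 of enol silane 10 in an open transition state (Mukaiyama aldol; closest precedent is the same catalyst class with silyl enol ethers of aryl ethyl ketones and aromatic aldehydes), which forms C2–C3, sets C2 as R under catalyst control and should give the syn adduct 14 with silyl transfer to the new oxygen. Fluoride then removes the trimethylsilyl group and the benzylic alkoxide adds to C8a of ring A, which carries fluorine and is ortho to the C4 carbonyl, in a 6-exo-trig addition–elimination through a Meisenheimer adduct (intramolecular SNAr, as used to close chromanones and chromones from 2-fluoroaryl ketones), so O1–C8a forms with retention at C2 and ring C is closed as 15. Because Me3Si–O is cleaved much faster than tBuMe2Si–O, the silyl ether at O3 should fall only after the ring is shut (16), and reversible enolisation of the 3-hydroxy ketone towards C4 then puts C3 under thermodynamic control, so the 2,3-trans isomer 17 (aryl and hydroxyl both equatorial, hydroxyl hydrogen-bonded to C4=O) should predominate. The step needs face selectivity at the aldehyde (catalyst), arylation of O1 and not O3 (O3 still silylated during closure), ring closure faster than retro-aldol (fluoride leaving group, ortho-acyl activation, low temperature) and no scrambling of C2 during the C3 equilibration (the 4'-oxygen is capped as its MOM ether, so no quinone methide can open the C2–O1 bond).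

Step 10
Reactants: 17 (2R,3R)-3-hydroxy-7-(methoxymethoxy)-2-[4-(methoxymethoxy)-3-(3-methylbut-2-en-1-yl)phenyl]-6,8-bis(3-methylbut-2-en-1-yl)-2,3-dihydro-4H-chromen-4-one
Product: 18 Lespeflorin B3, (2R,3R)-3,7-dihydroxy-2-[4-hydroxy-3-(3-methylbut-2-en-1-yl)phenyl]-6,8-bis(3-methylbut-2-en-1-yl)-2,3-dihydro-4H-chromen-4-one
Conditions: HCl (1.5 M in MeOH/H2O), 35 °C, argon
Reagents that add atoms: none
Why: Acid-catalysed transacetalisation of the two aryl MOM ethers to methanol (acetal cleavage), mild enough that the prenyl olefins and both stereocentres should be left untouched.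

**Compound list**

1 | 4-bromo-3-fluorophenol | Oc1ccc(Br)c(F)c1 | starting material
2 | 4-bromo-3-fluoro-2,6-diiodophenol | Oc1c(I)cc(Br)c(F)c1I | intermediate
3 | 1-bromo-2-fluoro-3,5-diiodo-4-(methoxymethoxy)benzene | COCOc1c(I)cc(Br)c(F)c1I | intermediate
4 | 1-bromo-2-fluoro-4-(methoxymethoxy)-3,5-bis(3-methylbut-2-en-1-yl)benzene | COCOc1c(CC=C(C)C)cc(Br)c(F)c1CC=C(C)C | intermediate
5 | methyl 2-[(tert-butyldimethylsilyl)oxy]acetate | COC(=O)CO[Si](C)(C)C(C)(C)C | starting material
6 | 2-[(tert-butyldimethylsilyl)oxy]-N-methoxy-N-methylacetamide | CON(C)C(=O)CO[Si](C)(C)C(C)(C)C | intermediate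
7 | [2-fluoro-4-(methoxymethoxy)-3,5-bis(3-methylbut-2-en-1-yl)phenyl]lithium | [Li]c1cc(CC=C(C)C)c(OCOC)c(CC=C(C)C)c1F | intermediate (not isolated)
8 | 2-[(tert-butyldimethylsilyl)oxy]-1-[2-fluoro-4-(methoxymethoxy)-3,5-bis(3-methylbut-2-en-1-yl)phenyl]ethan-1-one | CC(C)=CCc1cc(C(=O)CO[Si](C)(C)C(C)(C)C)c(F)c(CC=C(C)C)c1OCOC | intermediate
9 | lithium (Z)-2-[(tert-butyldimethylsilyl)oxy]-1-[2-fluoro-4-(methoxymethoxy)-3,5-bis(3-methylbut-2-en-1-yl)phenyl]ethen-1-olate | [Li]O/C(=C\O[Si](C)(C)C(C)(C)C)c1cc(CC=C(C)C)c(OCOC)c(CC=C(C)C)c1F | intermediate (not isolated)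
10 | tert-butyl{[(Z)-2-[2-fluoro-4-(methoxymethoxy)-3,5-bis(3-methylbut-2-en-1-yl)phenyl]-2-[(trimethylsilyl)oxy]ethenyl]oxy}dimethylsilane | C[Si](C)(C)O/C(=C\O[Si](C)(C)C(C)(C)C)c1cc(CC=C(C)C)c(OCOC)c(CC=C(C)C)c1F | intermediate
11 | 4-hydroxy-3-iodobenzaldehyde | O=Cc1ccc(O)c(I)c1 | starting material
12 | 3-iodo-4-(methoxymethoxy)benzaldehyde | COCOc1ccc(C=O)cc1I | intermediate
13 | 4-(methoxymethoxy)-3-(3-methylbut-2-en-1-yl)benzaldehyde | COCOc1ccc(C=O)cc1CC=C(C)C | intermediate
14 | (2S,3R)-2-[(tert-butyldimethylsilyl)oxy]-1-[2-fluoro-4-(methoxymethoxy)-3,5-bis(3-methylbut-2-en-1-yl)phenyl]-3-[4-(methoxymethoxy)-3-(3-methylbut-2-en-1-yl)phenyl]-3-[(trimethylsilyl)oxy]propan-1-one | CC(C)=CCc1cc(ccc1OCOC)[C@@H](O[Si](C)(C)C)[C@H](O[Si](C)(C)C(C)(C)C)C(=O)c1cc(CC=C(C)C)c(OCOC)c(CC=C(C)C)c1F | intermediate (not isolated)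
15 | (2R,3S)-3-[(tert-butyldimethylsilyl)oxy]-7-(methoxymethoxy)-2-[4-(methoxymethoxy)-3-(3-methylbut-2-en-1-yl)phenyl]-6,8-bis(3-methylbut-2-en-1-yl)-2,3-dihydro-4H-chromen-4-one | CC(C)=CCc1cc([C@H]2Oc3c(cc(CC=C(C)C)c(OCOC)c3CC=C(C)C)C(=O)[C@H]2O[Si](C)(C)C(C)(C)C)ccc1OCOC | intermediate (not isolated)
16 | (2R,3S)-3-hydroxy-7-(methoxymethoxy)-2-[4-(methoxymethoxy)-3-(3-methylbut-2-en-1-yl)phenyl]-6,8-bis(3-methylbut-2-en-1-yl)-2,3-dihydro-4H-chromen-4-one | CC(C)=CCc1cc([C@H]2Oc3c(cc(CC=C(C)C)c(OCOC)c3CC=C(C)C)C(=O)[C@H]2O)ccc1OCOC | intermediate (not isolated)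
17 | (2R,3R)-3-hydroxy-7-(methoxymethoxy)-2-[4-(methoxymethoxy)-3-(3-methylbut-2-en-1-yl)phenyl]-6,8-bis(3-methylbut-2-en-1-yl)-2,3-dihydro-4H-chromen-4-one | CC(C)=CCc1cc([C@H]2Oc3c(cc(CC=C(C)C)c(OCOC)c3CC=C(C)C)C(=O)[C@@H]2O)ccc1OCOC | intermediate
18 | Lespeflorin B3, (2R,3R)-3,7-dihydroxy-2-[4-hydroxy-3-(3-methylbut-2-en-1-yl)phenyl]-6,8-bis(3-methylbut-2-en-1-yl)-2,3-dihydro-4H-chromen-4-one | CC(C)=CCc1cc([C@H]2Oc3c(cc(CC=C(C)C)c(O)c3CC=C(C)C)C(=O)[C@@H]2O)ccc1O | target

**Count and risks**

Total: 10 steps. Longest linear sequence: 7 steps (steps 1, 2, 3, 5, 6, 9, 10).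

Step 9 (highest risk). Enantiomeric purity can be lost by retro-aldol of the benzylic alkoxide before ring closure. The silyl group on O3 can migrate to the new alkoxide, followed by closure of a five-membered ring through O3. The C3 equilibration can stay incomplete or be accompanied by base-induced ring opening at C2–O1. Fallback: ring C is closed from the oxygen side by the established chalcone epoxide route, which sets out from aldehyde 13 and comes back at target 18. Commercial 1-(2,4-dihydroxyphenyl)ethan-1-one is iodinated twice (N-iodosuccinimide) to 1-(2,4-dihydroxy-3,5-diiodophenyl)ethan-1-one F1. F1 is protected (NaH, MeOCH2Cl, DMF) as 1-[3,5-diiodo-2,4-bis(methoxymethoxy)phenyl]ethan-1-one F2. F2 is coupled twice with tributyl(3-methylbut-2-en-1-yl)stannane (Pd(PPh3)4, DMF) to 1-[2,4-bis(methoxymethoxy)-3,5-bis(3-methylbut-2-en-1-yl)phenyl]ethan-1-one F3. Claisen–Schmidt condensation of F3 with 13 (KOH, EtOH) gives (2E)-1-[2,4-bis(methoxymethoxy)-3,5-bis(3-methylbut-2-en-1-yl)phenyl]-3-[4-(methoxymethoxy)-3-(3-methylbut-2-en-1-yl)phenyl]prop-2-en-1-one F4. Juliá–Colonna epoxidation (poly-L-leucine, urea–H2O2, DBU, THF) attacks only the enone, leaves the prenyl olefins alone, and gives [2,4-bis(methoxymethoxy)-3,5-bis(3-methylbut-2-en-1-yl)phenyl]{(2R,3S)-3-[4-(methoxymethoxy)-3-(3-methylbut-2-en-1-yl)phenyl]oxiran-2-yl}methanone F5. HCl in MeOH then removes the three MOM groups, and the freed 2'-hydroxyl opens the epoxide at the benzylic carbon with inversion (6-endo) to give 18.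

Step 3. Oxidative addition can also occur at C–Br once the iodides are consumed, and part of the prenyl group can be transferred through its tertiary terminus, giving branched isomers. Fallback: halogen–metal exchange in place of cross-coupling, setting out from 3 and coming back at 4. Treatment of 3 with iPrMgCl·LiCl (1.05 equiv, THF, −40 °C) exchanges only iodine, first at the position flanked by fluorine and the MOM ether. CuBr·SMe2 and 1-bromo-3-methylbut-2-ene then give 1-bromo-2-fluoro-5-iodo-4-(methoxymethoxy)-3-(3-methylbut-2-en-1-yl)benzene F6. The same exchange and allylation on F6 give 4.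

Step 10. Each freed phenol can add under acid catalysis to its ortho-prenyl olefin (chroman formation), and the C2–O1 bond can open once the 4'-hydroxyl is free, which would epimerise C2. Fallback: aprotic silyl exchange in place of protic acetal hydrolysis, setting out from 17 and coming back at 18. Me3SiOTf and 2,2'-bipyridyl (MeCN, 0 °C) convert the aryl MOM ethers, and the 3-hydroxyl, into trimethylsilyl ethers, giving (2R,3R)-2-[3-(3-methylbut-2-en-1-yl)-4-[(trimethylsilyl)oxy]phenyl]-6,8-bis(3-methylbut-2-en-1-yl)-3,7-bis[(trimethylsilyl)oxy]-2,3-dihydro-4H-chromen-4-one F7. F7 is hydrolysed without purification (THF/H2O, citric acid, 0 °C) to 18.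

**Further compounds**

F1 | step 9 | 1-(2,4-dihydroxy-3,5-diiodophenyl)ethan-1-one | CC(=O)c1cc(I)c(O)c(I)c1O
F2 | step 9 | 1-[3,5-diiodo-2,4-bis(methoxymethoxy)phenyl]ethan-1-one | CC(=O)c1cc(I)c(OCOC)c(I)c1OCOC
F3 | step 9 | 1-[2,4-bis(methoxymethoxy)-3,5-bis(3-methylbut-2-en-1-yl)phenyl]ethan-1-one | CC(=O)c1cc(CC=C(C)C)c(OCOC)c(CC=C(C)C)c1OCOC
F4 | step 9 | (2E)-1-[2,4-bis(methoxymethoxy)-3,5-bis(3-methylbut-2-en-1-yl)phenyl]-3-[4-(methoxymethoxy)-3-(3-methylbut-2-en-1-yl)phenyl]prop-2-en-1-one | COCOc1ccc(/C=C/C(=O)c2cc(CC=C(C)C)c(OCOC)c(CC=C(C)C)c2OCOC)cc1CC=C(C)C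
F5 | step 9 | [2,4-bis(methoxymethoxy)-3,5-bis(3-methylbut-2-en-1-yl)phenyl]{(2R,3S)-3-[4-(methoxymethoxy)-3-(3-methylbut-2-en-1-yl)phenyl]oxiran-2-yl}methanone | O=C(c1cc(CC=C(C)C)c(OCOC)c(CC=C(C)C)c1OCOC)[C@@H]1O[C@H]1c1ccc(OCOC)c(CC=C(C)C)c1
F6 | step 3 | 1-bromo-2-fluoro-5-iodo-4-(methoxymethoxy)-3-(3-methylbut-2-en-1-yl)benzene | COCOc1c(I)cc(Br)c(F)c1CC=C(C)C
F7 | step 10 | (2R,3R)-2-[3-(3-methylbut-2-en-1-yl)-4-[(trimethylsilyl)oxy]phenyl]-6,8-bis(3-methylbut-2-en-1-yl)-3,7-bis[(trimethylsilyl)oxy]-2,3-dihydro-4H-chromen-4-one | CC(C)=CCc1cc([C@H]2Oc3c(cc(CC=C(C)C)c(O[Si](C)(C)C)c3CC=C(C)C)C(=O)[C@@H]2O[Si](C)(C)C)ccc1O[Si](C)(C)C
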